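## Retrosynthetic overview

1. The target is released from its 7-O-allyl ether by Pd(0) deallylation; allyl is the only protecting group carried on the flavonoid.
2. The pyranone (C) ring is the only ring built and is closed last, by Claisen–Schmidt condensation and Algar–Flynn–Oyamada oxidation of an A-ring acetophenone with a B-ring aldehyde. Rings A and B are bought as benzenes.
3. Key disconnection: the carbinol–isopropenyl C–C bond of the B-ring aldehyde. The carbinol carbon (normally an acceptor) is used as a sparteine-lithiated α-oxy carbanion and joined to an isopropenylboronate, so two donor carbons are coupled by a 1,2-metallate shift. This sets the (R) centre in the bond-forming operation.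
4. The lithiation substrate comes from 2-(2-methoxyphenyl)ethanol by carbamoylation, Rieche formylation para to OMe, and acetal formation.
5. The A-ring ketone comes from 2',4'-dihydroxy-6'-methoxyacetophenone by 4-O-allylation, Elbs para-hydroxylation and O-methylation.

Assumption: the target carbinol is (R) as read from the SMILES, and compounds 1, 6, 11 and (−)-sparteine are taken as catalogue items.

## Route

Step 1
Reactants: 1 1-(2,4-dihydroxy-6-methoxyphenyl)ethan-1-one
Product: 2 1-[2-hydroxy-6-methoxy-4-(prop-2-en-1-yloxy)phenyl]ethan-1-one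
Conditions: allyl bromide (1.05 equiv), K2CO3 (1.1 equiv), acetone, reflux
Reagents that add atoms: allyl bromide (C=CCBr)
Why: Williamson etherification in which the 4-OH (para to the acetyl, not hydrogen-bonded) is far more acidic and nucleophilic than the chelated 2-OH, so one equivalent of allyl bromide alkylates it selectively.

Step 2
Reactants: 2 1-[2-hydroxy-6-methoxy-4-(prop-2-en-1-yloxy)phenyl]ethan-1-one
Product: 4 1-[3,6-dihydroxy-2-methoxy-4-(prop-2-en-1-yloxy)phenyl]ethan-1-one, via aryl potassium sulfate 3 (not isolated)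
Conditions: K2S2O8 (1.2 equiv), 10% aq KOH, pyridine, 15–20 °C, 36 h; recover unreacted 2 at pH 5; then conc. HCl, Na2SO3, 85 °C, 30 min
Reagents that add atoms: potassium peroxodisulfate ([K+].[K+].[O-]S(=O)(=O)OOS(=O)(=O)[O-])
Why: Elbs persulfate oxidation, in which the phenoxide attacks peroxodisulfate through its free para carbon to give the aryl sulfate, which acid hydrolyses to the para-hydroquinone while the allyl ether and ketone are inert.

Step 3
Reactants: 4 1-[3,6-dihydroxy-2-methoxy-4-(prop-2-en-1-yloxy)phenyl]ethan-1-one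
Product: 5 1-[6-hydroxy-2,3-dimethoxy-4-(prop-2-en-1-yloxy)phenyl]ethan-1-one
Conditions: MeI (1.1 equiv), K2CO3 (1.1 equiv), acetone, 40 °C
Reagents that add atoms: iodomethane (CI)
Why: Selective Williamson O-methylation, because the new 3-OH is free whereas the 6-OH is locked in a hydrogen bond to the acetyl group and does not react with one equivalent of MeI.

Step 4
Reactants: 6 2-(2-methoxyphenyl)ethan-1-ol
Product: 7 2-(2-methoxyphenyl)ethyl N,N-diisopropylcarbamate
Conditions: NaH (1.2 equiv), THF, 0 °C; iPr2NCOCl (1.1 equiv), reflux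
Reagents that add atoms: N,N-diisopropylcarbamoyl chloride (CC(C)N(C(C)C)C(Cl)=O)
Why: O-carbamoylation of the sodium alkoxide installs the Hoppe N,N-diisopropylcarbamate that later directs and stabilises α-lithiation.

Step 5
Reactants: 7 2-(2-methoxyphenyl)ethyl N,N-diisopropylcarbamate
Product: 9 2-(5-formyl-2-methoxyphenyl)ethyl N,N-diisopropylcarbamate, via chloro(methoxy)methyl arene 8 (not isolated)
Conditions: Cl2CHOMe (1.5 equiv), TiCl4 (2.2 equiv), CH2Cl2, −10 to 0 °C; ice-water
Reagents that add atoms: dichloromethyl methyl ether (COC(Cl)Cl); water (O)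
Why: Rieche formylation (Friedel–Crafts type), in which the methoxy group directs the electrophile para to itself, onto the carbon that becomes C1' of the B ring, and the carbamate is stable to TiCl4.

Step 6
Reactants: 9 2-(5-formyl-2-methoxyphenyl)ethyl N,N-diisopropylcarbamate
Product: 10 2-[5-(dimethoxymethyl)-2-methoxyphenyl]ethyl N,N-diisopropylcarbamate
Conditions: HC(OMe)3 (neat, 5 equiv), p-TsOH·H2O (2 mol %), rt; Et3N quench
Reagents that add atoms: trimethyl orthoformate (COC(OC)OC)
Why: Acid-catalysed acetalisation masks the aldehyde, which would otherwise be attacked by s-BuLi and by the allylboronate formed in step 7.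

Step 7
Reactants: 10 2-[5-(dimethoxymethyl)-2-methoxyphenyl]ethyl N,N-diisopropylcarbamate; 11 4,4,5,5-tetramethyl-2-(prop-1-en-2-yl)-1,3,2-dioxaborolane
Product: 16 3-[(2R)-2-hydroxy-3-methylbut-3-en-1-yl]-4-methoxybenzaldehyde, via lithiated carbamate 12 (not isolated), via lithium boronate complex 13 (not isolated), via allylic pinacol boronate 14 (not isolated), via hydroxy acetal 15 (not isolated)
Conditions: s-BuLi (1.3 equiv), (−)-sparteine (1.3 equiv), Et2O, −78 °C, 5 h; 11 (1.5 equiv), −78 °C, 1 h; MgBr2·OEt2, −78 °C to reflux, 12 h; THF, 2 M NaOH, 30% H2O2, 0 °C to rt; Na2S2O3; 1 M HCl, rt, 30 min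
Reagents that add atoms: hydrogen peroxide (OO); water (O)
Why: Hoppe–Aggarwal lithiation–borylation, in which s-BuLi/(−)-sparteine removes the pro-S α-hydrogen to give a configurationally stable (S) α-oxy carbanion (the carbinol carbon with donor polarity) that adds to the alkenylboronate with retention, the isopropenyl group then migrates from boron to carbon anti to the departing carbamate (1,2-metallate shift, inversion), and stereoretentive C–B oxidation gives the (R)-carbinol before dilute acid unmasks the aldehyde.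

Step 8
Reactants: 5 1-[6-hydroxy-2,3-dimethoxy-4-(prop-2-en-1-yloxy)phenyl]ethan-1-one; 16 3-[(2R)-2-hydroxy-3-methylbut-3-en-1-yl]-4-methoxybenzaldehyde
Product: 19 3-hydroxy-2-{3-[(2R)-2-hydroxy-3-methylbut-3-en-1-yl]-4-methoxyphenyl}-5,6-dimethoxy-7-(prop-2-en-1-yloxy)-4H-chromen-4-one, via chalcone 17 (not isolated), via dihydroflavonol 18 (not isolated)
Conditions: 50% aq KOH (10 equiv), EtOH, rt, 48 h, N2; then MeOH, 30% H2O2 (5 equiv), 0 °C to rt, 4 h; 2 M HCl to pH 3
Reagents that add atoms: hydrogen peroxide (OO)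
Why: One-pot Claisen–Schmidt condensation and Algar–Flynn–Oyamada oxidative cyclisation, in which alkaline H2O2 takes the 2'-hydroxychalcone through the 3-hydroxyflavanone to the flavonol, the electron-rich 4-methoxyaryl group favouring 6-endo closure at the β-carbon, while the isolated alkenes, the allyl ether and the non-enolisable carbinol centre are untouched.

Step 9
Reactants: 19 3-hydroxy-2-{3-[(2R)-2-hydroxy-3-methylbut-3-en-1-yl]-4-methoxyphenyl}-5,6-dimethoxy-7-(prop-2-en-1-yloxy)-4H-chromen-4-one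
Product: 20 3,7-dihydroxy-2-{3-[(2R)-2-hydroxy-3-methylbut-3-en-1-yl]-4-methoxyphenyl}-5,6-dimethoxy-4H-chromen-4-one
Conditions: Pd(PPh3)4 (5 mol %), morpholine (5 equiv), THF, rt, Ar
Reagents that add atoms: none
Why: Tsuji–Trost deallylation, in which Pd(0) ionises the aryl allyl ether (the 7-oxychromone is an excellent leaving group) and morpholine traps the π-allyl complex, while the free allylic alcohol of the side chain is not ionised under these neutral conditions.

## Compound list

1 | 1-(2,4-dihydroxy-6-methoxyphenyl)ethan-1-one (2',4'-dihydroxy-6'-methoxyacetophenone) | CC(=O)c1c(O)cc(O)cc1OC | starting material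
2 | 1-[2-hydroxy-6-methoxy-4-(prop-2-en-1-yloxy)phenyl]ethan-1-one | CC(=O)c1c(O)cc(OCC=C)cc1OC | intermediate
3 | potassium 3-acetyl-4-hydroxy-2-methoxy-6-(prop-2-en-1-yloxy)phenyl sulfate (Elbs sulfate; not isolated) | CC(=O)c1c(O)cc(OCC=C)c(OS(=O)(=O)[O-])c1OC.[K+] | intermediate
4 | 1-[3,6-dihydroxy-2-methoxy-4-(prop-2-en-1-yloxy)phenyl]ethan-1-one | CC(=O)c1c(O)cc(OCC=C)c(O)c1OC | intermediate
5 | 1-[6-hydroxy-2,3-dimethoxy-4-(prop-2-en-1-yloxy)phenyl]ethan-1-one (A-ring ketone) | CC(=O)c1c(O)cc(OCC=C)c(OC)c1OC | intermediate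
6 | 2-(2-methoxyphenyl)ethan-1-ol | COc1ccccc1CCO | starting material
7 | 2-(2-methoxyphenyl)ethyl N,N-diisopropylcarbamate | COc1ccccc1CCOC(=O)N(C(C)C)C(C)C | intermediate
8 | 2-{5-[chloro(methoxy)methyl]-2-methoxyphenyl}ethyl N,N-diisopropylcarbamate (racemic at the chloro ether carbon; not isolated) | COc1ccc(C(Cl)OC)cc1CCOC(=O)N(C(C)C)C(C)C | intermediate
9 | 2-(5-formyl-2-methoxyphenyl)ethyl N,N-diisopropylcarbamate | COc1ccc(C=O)cc1CCOC(=O)N(C(C)C)C(C)C | intermediate
10 | 2-[5-(dimethoxymethyl)-2-methoxyphenyl]ethyl N,N-diisopropylcarbamate | COc1ccc(C(OC)OC)cc1CCOC(=O)N(C(C)C)C(C)C | intermediate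
11 | 4,4,5,5-tetramethyl-2-(prop-1-en-2-yl)-1,3,2-dioxaborolane (isopropenylboronic acid pinacol ester) | CC(=C)B1OC(C)(C)C(C)(C)O1 | starting material
12 | (1S)-2-[5-(dimethoxymethyl)-2-methoxyphenyl]-1-lithioethyl N,N-diisopropylcarbamate, as its (−)-sparteine complex (not isolated) | CC(C)N(C(C)C)C(=O)O[C@@H]([Li])Cc1cc(C(OC)OC)ccc1OC | intermediate
13 | lithium pinacolato(isopropenyl)borate carrying the (1S)-1-(diisopropylcarbamoyloxy)-2-[5-(dimethoxymethyl)-2-methoxyphenyl]ethyl group on boron (not isolated) | CC(C)N(C(C)C)C(=O)O[C@@H]([B-]1(C(C)=C)OC(C)(C)C(C)(C)O1)Cc1cc(C(OC)OC)ccc1OC.[Li+] | intermediate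
14 | 2-{(2R)-1-[5-(dimethoxymethyl)-2-methoxyphenyl]-3-methylbut-3-en-2-yl}-4,4,5,5-tetramethyl-1,3,2-dioxaborolane (not isolated) | C=C(C)[C@H](B1OC(C)(C)C(C)(C)O1)Cc1cc(C(OC)OC)ccc1OC | intermediate
15 | (2R)-1-[5-(dimethoxymethyl)-2-methoxyphenyl]-3-methylbut-3-en-2-ol (not isolated) | C=C(C)[C@H](O)Cc1cc(C(OC)OC)ccc1OC | intermediate
16 | 3-[(2R)-2-hydroxy-3-methylbut-3-en-1-yl]-4-methoxybenzaldehyde (B-ring aldehyde) | C=C(C)[C@H](O)Cc1cc(C=O)ccc1OC | intermediate
17 | (2E)-1-[6-hydroxy-2,3-dimethoxy-4-(prop-2-en-1-yloxy)phenyl]-3-{3-[(2R)-2-hydroxy-3-methylbut-3-en-1-yl]-4-methoxyphenyl}prop-2-en-1-one (not isolated) | C=C(C)[C@H](O)Cc1cc(/C=C/C(=O)c2c(O)cc(OCC=C)c(OC)c2OC)ccc1OC | intermediate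
18 | trans-3-hydroxy-2-{3-[(2R)-2-hydroxy-3-methylbut-3-en-1-yl]-4-methoxyphenyl}-5,6-dimethoxy-7-(prop-2-en-1-yloxy)-2,3-dihydro-4H-chromen-4-one (both trans C2/C3 diastereomers; not isolated) | C=C(C)[C@H](O)Cc1cc(C2Oc3cc(OCC=C)c(OC)c(OC)c3C(=O)C2O)ccc1OC | intermediate
19 | 3-hydroxy-2-{3-[(2R)-2-hydroxy-3-methylbut-3-en-1-yl]-4-methoxyphenyl}-5,6-dimethoxy-7-(prop-2-en-1-yloxy)-4H-chromen-4-one | C=C(C)[C@H](O)Cc1cc(-c2oc3cc(OCC=C)c(OC)c(OC)c3c(=O)c2O)ccc1OC | intermediate
20 | 3,7-dihydroxy-2-{3-[(2R)-2-hydroxy-3-methylbut-3-en-1-yl]-4-methoxyphenyl}-5,6-dimethoxy-4H-chromen-4-one | C=C(C)[C@H](O)Cc1cc(-c2oc3cc(O)c(OC)c(OC)c3c(=O)c2O)ccc1OC | target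

## Step count and risks

Total steps: 9 (steps 1–3 make the A-ring ketone, steps 4–7 the B-ring aldehyde, steps 8–9 join and finish).
Longest linear sequence: 6 steps (6 → 7 → 9 → 10 → 16 → 19 → 20).

The three steps most likely to fail:

Step 7. The 1,2-shift of a pinacol boronate complex derived from a primary carbamate can be slow. Benzylic deprotonation with elimination to the styrene can compete with α-lithiation, and the enantiomer ratio depends on clean low-temperature handling. The fallback sets out from 10. It keeps the sparteine-mediated lithiation to 12 but traps the carbanion directly with acetone (electrophilic substitution with retention, which gives the same absolute sense). This gives (2R)-1-[5-(dimethoxymethyl)-2-methoxyphenyl]-3-hydroxy-3-methylbutan-2-yl N,N-diisopropylcarbamate F1. Dehydration of the tertiary alcohol toward a methyl group with SOCl2/pyridine at 0 °C gives (2R)-1-[5-(dimethoxymethyl)-2-methoxyphenyl]-3-methylbut-3-en-2-yl N,N-diisopropylcarbamate F2. LiAlH4 in refluxing THF removes the carbamate, and the fallback comes back to the route at 15, which the dilute-acid treatment of step 7 turns into 16. Because it shares the lithiation, this fallback covers failure of the borylation, migration or oxidation, not failure of the deprotonation itself.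

Step 8. The 6'-methoxy group of the chalcone is known to divert Algar–Flynn–Oyamada reactions toward aurones (5-exo closure), and the doubly ortho-substituted ketone condenses slowly. The fallback sets out from chalcone 17, isolated after the KOH stage without adding peroxide. Catalytic I2 in DMSO at 120 °C cyclises and dehydrogenates it to the flavone 2-{3-[(2R)-2-hydroxy-3-methylbut-3-en-1-yl]-4-methoxyphenyl}-5,6-dimethoxy-7-(prop-2-en-1-yloxy)-4H-chromen-4-one F3. LDA (3.3 equiv, THF, −78 °C) removes the C3 proton (and the carbinol proton), and B(OMe)3 gives dimethyl [2-{3-[(2R)-2-hydroxy-3-methylbut-3-en-1-yl]-4-methoxyphenyl}-5,6-dimethoxy-4-oxo-7-(prop-2-en-1-yloxy)-4H-chromen-3-yl]boronate F4. Oxidation with H2O2/AcOH brings the fallback back to the route at 19.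

Step 2. Elbs oxidations rarely exceed 30–45% conversion (unreacted 2 is recycled), and sulfate radicals could attack the allyl ether. The fallback sets out from 2. PhI(OAc)2 (2.2 equiv) in MeOH at 0 °C oxidises the phenol at its free para position to the quinone monoketal 2-acetyl-3,4,4-trimethoxy-5-(prop-2-en-1-yloxy)cyclohexa-2,5-dien-1-one F5. Zn in AcOH reduces it with loss of methanol directly to the para-methoxyphenol, so the fallback comes back to the route at 5 and bypasses 3, 4 and step 3.

## Further compounds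

F1 | step 7 | (2R)-1-[5-(dimethoxymethyl)-2-methoxyphenyl]-3-hydroxy-3-methylbutan-2-yl N,N-diisopropylcarbamate | CC(C)N(C(C)C)C(=O)O[C@@H](C(C)(C)O)Cc1cc(C(OC)OC)ccc1OC
F2 | step 7 | (2R)-1-[5-(dimethoxymethyl)-2-methoxyphenyl]-3-methylbut-3-en-2-yl N,N-diisopropylcarbamate | CC(C)N(C(C)C)C(=O)O[C@@H](C(C)=C)Cc1cc(C(OC)OC)ccc1OC
F3 | step 8 | 2-{3-[(2R)-2-hydroxy-3-methylbut-3-en-1-yl]-4-methoxyphenyl}-5,6-dimethoxy-7-(prop-2-en-1-yloxy)-4H-chromen-4-one | C=C(C)[C@H](O)Cc1cc(-c2cc(=O)c3c(OC)c(OC)c(OCC=C)cc3o2)ccc1OC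
F4 | step 8 | dimethyl [2-{3-[(2R)-2-hydroxy-3-methylbut-3-en-1-yl]-4-methoxyphenyl}-5,6-dimethoxy-4-oxo-7-(prop-2-en-1-yloxy)-4H-chromen-3-yl]boronate | C=C(C)[C@H](O)Cc1cc(-c2oc3cc(OCC=C)c(OC)c(OC)c3c(=O)c2B(OC)OC)ccc1OC
F5 | step 2 | 2-acetyl-3,4,4-trimethoxy-5-(prop-2-en-1-yloxy)cyclohexa-2,5-dien-1-one | CC(=O)C1=C(OC)C(OC)(OC)C(OCC=C)=CC1=O
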